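## Structural features

The target is a single carbocycle, a cyclohex-2-en-1-one with no second ring. C1 is the ketone, C2 carries a hydroxymethyl group and forms the ring double bond with C3, C4 carries an isobutyrate, C5 an isopropyl group, and C6 the ester of (E)-4-hydroxy-2-methylbut-2-enoic (4-hydroxytiglic) acid. The three stereocentres C4, C5 and C6 are contiguous and are (4S,5S,6R) in this numbering: the C6 oxygen is trans and the C4 oxygen cis to the isopropyl group. The fragile points are the C6 ester α to the ketone (epimerisation, acyl shift), the allylic C4 ester, two free primary allylic alcohols next to two different secondary esters, and a ring that is only two eliminations away from a phenol, so every β-acyloxy ketone on the way is a hazard. The real difficulty is the distinction between C4 and C6: two oxygenated carbons flanking C5 that need different acyl groups, opposite relationships to isopropyl and different neighbours (alkene CH at C3, ketone at C1). The key step exploits exactly this pair. With C1 and C3 levelled to CH2 and an exocyclic methylene on C2, the ring has a constitutional twofold axis through C2 and C5, C4 and C6 are the same kind of carbinol, and in the trans diol (both carbinols S) C5 is not a stereocentre. Both C6–C1 and C4–C3 can then be formed by the same catalyst-controlled carbonyl allylation, and the isopropyl group later tells the equatorial C6 hydroxyl from the axial C4 hydroxyl.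

## Logic of the disconnections

19 from 18: the two O–Si bonds are cut. Both primary allylic hydroxyls must be masked while the ring is oxidised and acylated, and one fluoride step frees them together. The forward step must leave two secondary esters, the α-acyloxy ketone and the allylic ester untouched, so it must be non-basic and only weakly acidic.

18 from 17 from 16: the C1–O bonds are cut (ketone to carbinol to CH2). C1 is the only ring methylene left in 16 and sits on the more substituted alkene carbon, the position that selenium dioxide oxidises without moving the double bond. Keeping C1 as CH2 until here removes the α-acyloxy ketone, and with it the lability of C6, from all earlier intermediates. The forward step must put oxygen on C1 and not on the silyloxymethyl carbon or on C3. Hydrogen-abstraction oxidants are avoided because the allyl radical could be trapped at either end.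

16 from 15 from 14: the acyl C–O bond of the C4 ester is cut, then the C4–H bond (15 back to the ketone of 14). The C4 ketone is what fixes the position of the ring alkene one stage earlier, so C4 is re-created afterwards under control of C5. The forward reduction must be 1,2 and must place the hydroxyl cis to isopropyl. The acylation must cope with a hindered axial allylic alcohol.

14 from 13, 13 from 11 through 12, 11 from 10: the O–Si bond of 14 is cut first. The C2=C3 bond and the free hydroxymethyl of 13 are then traced back to the spiro-epoxide and C4 ketone of 12 (retro-E1cB, re-forming the C2–O bond), 12 to the carbinol of 11, and 11 to the exocyclic alkene of 10 (both epoxide C–O bonds). In 12 only C3–H2 lies between the carbonyl and the epoxide carbon, so the alkene can only end at C2=C3 with the oxygen on the exocyclic carbon. This removes the enone and the primary alcohol and leaves one isolated alkene and one secondary alcohol. The forward steps need epoxidation of the 1,1-disubstituted alkene only, and an epoxide opening that is faster than loss of the C6 carboxylate from the same ketone. The primary hydroxyl that appears in 13 must be silylated before the C4 chemistry.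

10 from 5 and 9: the acyl C–O bond at C6 is cut. This is where the two carbinols of 5 are told apart, and it is the step that turns C5 into a stereocentre and so fixes the absolute configuration of the whole C4–C6 triad. It leads to a diol with both hydroxyls free. The forward acylation must take the hydroxyl trans to isopropyl and stop at the monoester. Both carbinols of 5 must have the same configuration, because the cis diol would be meso and the distinction would then be between enantiotopic groups.

9 from 8, 8 from 6 and 7: the O–ethyl bond is cut (hydrolysis), then the C2=C3 bond of the side chain (olefination). The side chain is made separately so that its geometry is settled before it meets the ring. The olefination must give the E isomer.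

5 from 2 and 3 through 4: the ring bonds C6–C1 and C4–C3 are cut. Each joins a carbinol carbon to an allyl terminus, the retron of carbonyl allylation. Both aldehydes are taken from 2 at the alcohol level and both allyl termini from 3. The cut gives the ring, two stereocentres and all ten ring-bound carbons from two achiral pieces. The forward step needs two additions of the same catalyst-controlled sense, the second one intramolecular within 4, C- and not O-allylation, and ring closure faster than a second intermolecular allylation. For that reason 3 is used in equimolar amount and added slowly, not in excess.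

2 from 1: the two C(=O)–OEt bonds are cut (reduction). This reaches a commercial malonate and has no selectivity demand.

## Other disconnections considered

Alternative 1: The ring is cut at C1–C6 and C4–C5, which gives the pyrone A1 as the diene (C1 to C4) and the (E)-enol ether A2 as the C5–C6 unit. The forward step is an inverse-demand Diels–Alder reaction under a chiral Lewis acid that should give the bridged lactone A3 with the alkoxy group endo and the isopropyl group exo.
- In its favour: one step closes the carbocycle and sets C4, C5 and C6 together. The E geometry gives the trans C5/C6 pair, the endo rule places the C6 oxygen, and the lactone oxygen on C4 is cis to isopropyl. The C2=C3 alkene is in place and the C4 and C6 oxygens arrive already differentiated (lactone against benzyl ether). On stereocontrol, on oxygen differentiation and on precedent of the key reaction it is the better plan.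
- Against it here: in A3 both carboxyl carbons of A1 (lactone carbonyl and ester) sit on the bridgehead that is C1, the future ketone, and C2 is a bare alkene CH. C1 would have to lose two carbons (lactone opening, then degradation of a malonate-type centre to a ketone), and the hydroxymethyl group would have to be added to C2 by a separate Morita–Baylis–Hillman-type step. The skeleton is also prone to decarboxylative retro-cycloaddition on heating, and A2 is a hindered, sluggish dienophile.
- Comparison: structurally it maps the stereotriad well and the C1/C2 carbon pattern badly, whereas the chosen plan has every carbon in place and pays with one C–H oxidation. Mechanistically it is an established cycloaddition against an untested tandem. In step economy it is expected to be longer after its key step.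

Alternative 2: No ring bond is cut. The ring is taken as the quinone monoketal A4 and the cuts are C5–isopropyl and C6–O. The forward step is a copper-catalysed enantioselective 1,4-addition of the dialkylzinc A5 to one enone of A4, then silylation of the zinc enolate and peracid (Rubottom) oxidation in the same flask to give the hydroxy enone A6.
- In its favour: after one operation the C1 ketone, the C2=C3 alkene and a free C6 hydroxyl trans to isopropyl are present at the correct oxidation levels, which is where the chosen plan is weakest (steps 11 and 12). C6 and C4 are differentiated by construction (hydroxyl against ketal), and the C4 ketone can later be reduced cis to isopropyl as in the chosen route. In step count and in oxidation-state economy at C1 and C6 it is the equal or the better, and its catalysis is established.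
- Against it here: transfer of a secondary alkyl group from zinc is slower and usually less selective than that of the primary groups for which this desymmetrisation is best known. The C2 hydroxymethyl carbon is missing and must be added by a Morita–Baylis–Hillman-type reaction on a hindered, base-sensitive enone. Unveiling the C4 ketone next to the C1 enone gives a cyclohex-2-ene-1,4-dione that can tautomerise to a hydroquinone through C5–H and C6–H, so C1 has to be masked while C4 is reduced and acylated.
- Comparison: that masking is a redox detour of the same kind as the C4 oxidation and reduction in the chosen route. The chosen plan brings the C2 carbon with the ring and never passes through an ene-dione, but it rests on a new reaction.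

Alternative 3: The cut is C5–C6, which opens the ring to the Z-vinylglyoxal A7. Its aldehyde carbon is C6, its keto carbon C1, and the trisubstituted alkene on C4 is the latent isopropyl group. The forward step is a Lewis acid-promoted intramolecular carbonyl-ene reaction that should give the cyclohexenone A8 with the C6 hydroxyl next to the C1 ketone and an isopropenyl group on C5.
- In its favour: every ring atom of A8 is at its final oxidation level and the C4 isobutyrate is already in place. Only C6 acylation, hydrogenation of the isopropenyl group and desilylation remain. No C–H oxidation is needed and C4 and C6 are differentiated by construction. On the length and safety of the end game it is the better plan, and the carbonyl-ene reaction is a known reaction type.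
- Against it here: the absolute configuration rests on a C4 stereocentre that must be set beforehand in a sensitive acyclic precursor (a Z-enone attached to a vicinal dicarbonyl, open to hydration, Z to E isomerisation and ionisation of the allylic ester under Lewis acid). The 4,5-cis and 5,6-trans outcome depends on a transition state in which the C4 ester must sit axial. The isopropenyl group must be hydrogenated in the presence of the enone and the side-chain alkene. The synthesis of A7 is several steps in itself.
- Comparison: the chosen plan has a two-step front end with catalyst control and a long end game, and this alternative has the reverse. Overall step counts are expected to be similar.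

Key step: step 2

Assumption: (S)-Cl,MeO-BIPHEP is taken as the ligand enantiomer that leads to the (S)-carbinols of 5, by analogy with the intermolecular reaction; if the sense proves opposite, the (R)-ligand is used.
Abbreviation: TBS = tert-butyldimethylsilyl. Ring atoms keep the numbering C1 to C6 of the target in all intermediates.

## Steps

Step 1
Reactants: 1 diethyl 2-(propan-2-yl)propanedioate (diethyl isopropylmalonate)
Product: 2 2-(propan-2-yl)propane-1,3-diol
Conditions: LiAlH4, THF, 0 °C to reflux; then H2O, 15% aqueous NaOH, H2O
Reagents that add atoms: none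
Why: Hydride reduction of both ester groups to primary alcohols is a standard reaction; no stereocentre is involved.

Step 2
Reactants: 2 2-(propan-2-yl)propane-1,3-diol; 3 2-methylidenepropane-1,3-diyl diacetate
Product: 5 (1S,3S)-5-methylidene-2-(propan-2-yl)cyclohexane-1,3-diol, via acyclic hydroxy allylic acetate 4 (not isolated)
Conditions: [Ir(cod)Cl]2 (5 mol%), (S)-Cl,MeO-BIPHEP (10 mol%), 4-chloro-3-nitrobenzoic acid (20 mol%), Cs2CO3 (40 mol%), 1,4-dioxane, 100 °C; 3 (1.0 equiv) added over 6 h at 0.1 M, then dilution to 0.02 M
Reagents that add atoms: none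
Why: Proposed new method: the cyclometallated C,O-benzoate formed from [Ir(cod)Cl]2, the bisphosphine and the nitrobenzoic acid should dehydrogenate one carbinol of 2, ionise one acetate of 3 from the monovalent state to a π-allyl complex of trivalent iridium and add the allyl group to the transient aldehyde through a closed chair transition state, which gives 4 (C6–C1 bond). Repetition of the sequence inside 4 (dehydrogenation of the remaining primary alcohol, ionisation of the remaining acetate) should deliver the tethered allyl terminus to the second aldehyde and form C4–C3. The closest known reactions are the two-directional iridium-catalysed C-allylation of 2-substituted propane-1,3-diols with allyl acetate from the alcohol oxidation level and ring-forming additions of 2-(metallomethyl)allyl units to aldehydes; a ring-closing version with a bis-allylic donor is not known. The ring closes by 6-exo-trig attack of the allyl terminus on the carbonyl carbon through a bicyclo[3.3.1]-like transition state, and the central allyl carbon becomes the methylene-bearing ring atom C2. Both carbinol centres (1S,3S) are set by the ligand-defined iridium centre and not by the substrate; the configuration at the isopropyl-bearing carbon of 4 is irrelevant because both epimers converge on 5, in which that carbon is not stereogenic. The step needs C- over O-allylation (the trivalent allyl complex is nucleophilic at carbon), ring closure over a second intermolecular allylation (equimolar 3, dilution once 3 is consumed, and a three-atom tether that allows only the six-membered closure) and no re-oxidation of the secondary homoallylic alcohols (they are dehydrogenated far more slowly than primary carbinols, as in the known diol allylations).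

Step 3
Reactants: 6 2-[(tert-butyldimethylsilyl)oxy]acetaldehyde; 7 ethyl 2-(triphenyl-λ5-phosphanylidene)propanoate
Product: 8 ethyl (2E)-4-[(tert-butyldimethylsilyl)oxy]-2-methylbut-2-enoate
Conditions: CH2Cl2, 0 °C to rt
Reagents that add atoms: none
Why: Wittig olefination with a stabilised α-methyl ylide, which should give the E-trisubstituted enoate (tiglate geometry) with high selectivity.

Step 4
Reactants: 8 ethyl (2E)-4-[(tert-butyldimethylsilyl)oxy]-2-methylbut-2-enoate
Product: 9 (2E)-4-[(tert-butyldimethylsilyl)oxy]-2-methylbut-2-enoic acid
Conditions: LiOH, THF/MeOH/H2O, rt; then 1 M HCl to pH 4, 0 °C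
Reagents that add atoms: lithium hydroxide, [Li+].[OH-] (oxygen of the acid hydroxyl)
Why: Saponification of an unhindered ethyl ester; the primary silyl ether and the E alkene should survive mild hydroxide and a brief cold acidification.

Step 5
Reactants: 5 (1S,3S)-5-methylidene-2-(propan-2-yl)cyclohexane-1,3-diol; 9 (2E)-4-[(tert-butyldimethylsilyl)oxy]-2-methylbut-2-enoic acid
Product: 10 (1S,2S,3S)-3-hydroxy-5-methylidene-2-(propan-2-yl)cyclohexyl (2E)-4-[(TBS)oxy]-2-methylbut-2-enoate
Conditions: DCC, DMAP (cat.), CH2Cl2, −20 to 0 °C, 9 (1.0 equiv) added slowly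
Reagents that add atoms: none
Why: Steglich esterification; in the chair with isopropyl equatorial the hydroxyl trans to isopropyl is equatorial and the other axial, the same pair as menthol and neomenthol, of which the equatorial alcohol is acylated clearly faster. Taking the hydroxyl trans to isopropyl makes it C6 and turns C5 into a stereocentre (S).

Step 6
Reactants: 10 (1S,2S,3S)-3-hydroxy-5-methylidene-2-(propan-2-yl)cyclohexyl (2E)-4-[(TBS)oxy]-2-methylbut-2-enoate
Product: 11 (5S,6S,7S)-7-hydroxy-6-(propan-2-yl)-1-oxaspiro[2.5]octan-5-yl (2E)-4-[(TBS)oxy]-2-methylbut-2-enoate (both configurations at the spiro carbon)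
Conditions: mCPBA, NaHCO3, CH2Cl2, 0 °C
Reagents that add atoms: 3-chloroperoxybenzoic acid, O=C(OO)c1cccc(Cl)c1
Why: Prilezhaev epoxidation; the isolated 1,1-disubstituted alkene is far more nucleophilic than the ester-conjugated alkene of the side chain. The new spiro centre is destroyed in step 7, so its configuration does not matter.

Step 7
Reactants: 11 (5S,6S,7S)-7-hydroxy-6-(propan-2-yl)-1-oxaspiro[2.5]octan-5-yl (2E)-4-[(TBS)oxy]-2-methylbut-2-enoate
Product: 13 (1S,6R)-3-(hydroxymethyl)-5-oxo-6-(propan-2-yl)cyclohex-3-en-1-yl (2E)-4-[(TBS)oxy]-2-methylbut-2-enoate, via spiro-epoxy ketone 12 (not isolated)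
Conditions: Dess–Martin periodinane, NaHCO3, CH2Cl2, 0 °C to rt; aqueous Na2S2O3/NaHCO3 wash; crude ketone, Et3N, CH2Cl2, 0 °C
Reagents that add atoms: none
Why: Dess–Martin oxidation of the C4 carbinol gives a β,γ-epoxy ketone in which only C3–H2 lies between the carbonyl and the epoxide carbon, so E1cB opening with a mild amine base can only give the C2=C3 enone with the hydroxymethyl group on C2. The C3 methylene is less hindered than the C5 methine and its elimination releases epoxide strain, which should keep the C6 ester in place.

Step 8
Reactants: 13 (1S,6R)-3-(hydroxymethyl)-5-oxo-6-(propan-2-yl)cyclohex-3-en-1-yl (2E)-4-[(TBS)oxy]-2-methylbut-2-enoate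
Product: 14 (1S,6R)-3-{[(TBS)oxy]methyl}-5-oxo-6-(propan-2-yl)cyclohex-3-en-1-yl (2E)-4-[(TBS)oxy]-2-methylbut-2-enoate
Conditions: TBSCl, imidazole, CH2Cl2, 0 °C
Reagents that add atoms: tert-butyl(chloro)dimethylsilane, CC(C)(C)[Si](C)(C)Cl
Why: Silylation of a primary allylic alcohol under weakly basic conditions that a β-acyloxy ketone should tolerate.

Step 9
Reactants: 14 (1S,6R)-3-{[(TBS)oxy]methyl}-5-oxo-6-(propan-2-yl)cyclohex-3-en-1-yl (2E)-4-[(TBS)oxy]-2-methylbut-2-enoate
Product: 15 (1S,5S,6S)-3-{[(TBS)oxy]methyl}-5-hydroxy-6-(propan-2-yl)cyclohex-3-en-1-yl (2E)-4-[(TBS)oxy]-2-methylbut-2-enoate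
Conditions: LiBH(s-Bu)3, THF, −78 °C; saturated aqueous NH4Cl
Reagents that add atoms: none
Why: Substrate-controlled 1,2-reduction: bulky trialkylborohydrides reduce β,β-disubstituted cyclohexenones at the carbonyl and approach from the equatorial direction, as in the reduction of menthone to neomenthol. The hydride should therefore arrive trans to the C5 isopropyl group and leave the C4 hydroxyl cis to it (4S); esters are not reduced at −78 °C.

Step 10
Reactants: 15 (1S,5S,6S)-3-{[(TBS)oxy]methyl}-5-hydroxy-6-(propan-2-yl)cyclohex-3-en-1-yl (2E)-4-[(TBS)oxy]-2-methylbut-2-enoate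
Product: 16 (1S,5S,6R)-3-{[(TBS)oxy]methyl}-5-(2-methylpropanoyloxy)-6-(propan-2-yl)cyclohex-3-en-1-yl (2E)-4-[(TBS)oxy]-2-methylbut-2-enoate
Conditions: (i-PrCO)2O, DMAP, Et3N, CH2Cl2, rt
Reagents that add atoms: 2-methylpropanoic anhydride, CC(C)C(=O)OC(=O)C(C)C
Why: DMAP-catalysed acylation of the hindered axial allylic alcohol, with retention at C4 (the descriptor at C5 changes only because the priorities change).

Step 11
Reactants: 16 (1S,5S,6R)-3-{[(TBS)oxy]methyl}-5-(2-methylpropanoyloxy)-6-(propan-2-yl)cyclohex-3-en-1-yl (2E)-4-[(TBS)oxy]-2-methylbut-2-enoate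
Product: 17 (1R,5S,6S)-3-{[(TBS)oxy]methyl}-2-hydroxy-5-(2-methylpropanoyloxy)-6-(propan-2-yl)cyclohex-3-en-1-yl (2E)-4-[(TBS)oxy]-2-methylbut-2-enoate (either configuration at the new carbinol)
Conditions: SeO2 (0.5 equiv), t-BuOOH, CH2Cl2, rt
Reagents that add atoms: tert-butyl hydroperoxide, CC(C)(C)OO; selenium dioxide, O=[Se]=O (delivers the oxygen and is regenerated by the hydroperoxide)
Why: Selenium dioxide allylic hydroxylation (ene reaction, then [2,3]-sigmatropic shift), which returns the double bond to C2=C3 and oxidises the ring methylene on the more substituted alkene carbon, as in the conversion of 1-methylcyclohexene into 2-methylcyclohex-2-enol. The new C1 carbinol centre is removed in step 12.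

Step 12
Reactants: 17 (1R,5S,6S)-3-{[(TBS)oxy]methyl}-2-hydroxy-5-(2-methylpropanoyloxy)-6-(propan-2-yl)cyclohex-3-en-1-yl (2E)-4-[(TBS)oxy]-2-methylbut-2-enoate
Product: 18 (1R,5S,6S)-3-{[(TBS)oxy]methyl}-5-(2-methylpropanoyloxy)-2-oxo-6-(propan-2-yl)cyclohex-3-en-1-yl (2E)-4-[(TBS)oxy]-2-methylbut-2-enoate
Conditions: Dess–Martin periodinane, NaHCO3, CH2Cl2, 0 °C to rt
Reagents that add atoms: none
Why: Dess–Martin oxidation of a secondary allylic alcohol to the enone under non-basic conditions that should not epimerise the α-acyloxy centre C6.

Step 13
Reactants: 18 (1R,5S,6S)-3-{[(TBS)oxy]methyl}-5-(2-methylpropanoyloxy)-2-oxo-6-(propan-2-yl)cyclohex-3-en-1-yl (2E)-4-[(TBS)oxy]-2-methylbut-2-enoate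
Product: 19 (1R,5S,6S)-3-(hydroxymethyl)-5-(2-methylpropanoyloxy)-2-oxo-6-(propan-2-yl)cyclohex-3-en-1-yl (2E)-4-hydroxy-2-methylbut-2-enoate (CNP0254776.1)
Conditions: HF·pyridine, pyridine, THF, 0 °C to rt
Reagents that add atoms: none
Why: Buffered fluoride cleavage of two primary silyl ethers; the medium should be neither basic enough to epimerise C6 or move acyl groups nor acidic enough to ionise the C4 allylic ester.

## Compound list

1 | diethyl 2-(propan-2-yl)propanedioate | CCOC(=O)C(C(C)C)C(=O)OCC | starting material
2 | 2-(propan-2-yl)propane-1,3-diol | CC(C)C(CO)CO | intermediate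
3 | 2-methylidenepropane-1,3-diyl diacetate | C=C(COC(C)=O)COC(C)=O | starting material
4 | (4S)-4-hydroxy-5-(hydroxymethyl)-6-methyl-2-methylideneheptyl acetate (both epimers at C5) | CC(=O)OCC(=C)C[C@H](O)C(CO)C(C)C | intermediate (not isolated)
5 | (1S,3S)-5-methylidene-2-(propan-2-yl)cyclohexane-1,3-diol | O[C@H]1CC(=C)C[C@H](O)C1C(C)C | intermediate
6 | 2-[(tert-butyldimethylsilyl)oxy]acetaldehyde | O=CCO[Si](C)(C)C(C)(C)C | starting material
7 | ethyl 2-(triphenyl-λ5-phosphanylidene)propanoate | CCOC(=O)C(C)=P(c1ccccc1)(c1ccccc1)c1ccccc1 | starting material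
8 | ethyl (2E)-4-[(tert-butyldimethylsilyl)oxy]-2-methylbut-2-enoate | C/C(=C\CO[Si](C)(C)C(C)(C)C)C(=O)OCC | intermediate
9 | (2E)-4-[(tert-butyldimethylsilyl)oxy]-2-methylbut-2-enoic acid | C/C(=C\CO[Si](C)(C)C(C)(C)C)C(=O)O | intermediate
10 | (1S,2S,3S)-3-hydroxy-5-methylidene-2-(propan-2-yl)cyclohexyl (2E)-4-[(TBS)oxy]-2-methylbut-2-enoate | C/C(=C\CO[Si](C)(C)C(C)(C)C)C(=O)O[C@H]1CC(=C)C[C@H](O)[C@@H]1C(C)C | intermediate
11 | (5S,6S,7S)-7-hydroxy-6-(propan-2-yl)-1-oxaspiro[2.5]octan-5-yl (2E)-4-[(TBS)oxy]-2-methylbut-2-enoate, both spiro epimers | C/C(=C\CO[Si](C)(C)C(C)(C)C)C(=O)O[C@H]1CC2(CO2)C[C@H](O)[C@@H]1C(C)C | intermediate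
12 | (5S,6R)-7-oxo-6-(propan-2-yl)-1-oxaspiro[2.5]octan-5-yl (2E)-4-[(TBS)oxy]-2-methylbut-2-enoate, both spiro epimers | C/C(=C\CO[Si](C)(C)C(C)(C)C)C(=O)O[C@H]1CC2(CO2)CC(=O)[C@@H]1C(C)C | intermediate (not isolated)
13 | (1S,6R)-3-(hydroxymethyl)-5-oxo-6-(propan-2-yl)cyclohex-3-en-1-yl (2E)-4-[(TBS)oxy]-2-methylbut-2-enoate | C/C(=C\CO[Si](C)(C)C(C)(C)C)C(=O)O[C@H]1CC(CO)=CC(=O)[C@@H]1C(C)C | intermediate
14 | (1S,6R)-3-{[(TBS)oxy]methyl}-5-oxo-6-(propan-2-yl)cyclohex-3-en-1-yl (2E)-4-[(TBS)oxy]-2-methylbut-2-enoate | C/C(=C\CO[Si](C)(C)C(C)(C)C)C(=O)O[C@H]1CC(CO[Si](C)(C)C(C)(C)C)=CC(=O)[C@@H]1C(C)C | intermediate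
15 | (1S,5S,6S)-3-{[(TBS)oxy]methyl}-5-hydroxy-6-(propan-2-yl)cyclohex-3-en-1-yl (2E)-4-[(TBS)oxy]-2-methylbut-2-enoate | C/C(=C\CO[Si](C)(C)C(C)(C)C)C(=O)O[C@H]1CC(CO[Si](C)(C)C(C)(C)C)=C[C@H](O)[C@@H]1C(C)C | intermediate
16 | (1S,5S,6R)-3-{[(TBS)oxy]methyl}-5-(2-methylpropanoyloxy)-6-(propan-2-yl)cyclohex-3-en-1-yl (2E)-4-[(TBS)oxy]-2-methylbut-2-enoate | C/C(=C\CO[Si](C)(C)C(C)(C)C)C(=O)O[C@H]1CC(CO[Si](C)(C)C(C)(C)C)=C[C@H](OC(=O)C(C)C)[C@@H]1C(C)C | intermediate
17 | (1R,5S,6S)-3-{[(TBS)oxy]methyl}-2-hydroxy-5-(2-methylpropanoyloxy)-6-(propan-2-yl)cyclohex-3-en-1-yl (2E)-4-[(TBS)oxy]-2-methylbut-2-enoate, either configuration at C2 of the ring name | C/C(=C\CO[Si](C)(C)C(C)(C)C)C(=O)O[C@H]1C(O)C(CO[Si](C)(C)C(C)(C)C)=C[C@H](OC(=O)C(C)C)[C@@H]1C(C)C | intermediate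
18 | (1R,5S,6S)-3-{[(TBS)oxy]methyl}-5-(2-methylpropanoyloxy)-2-oxo-6-(propan-2-yl)cyclohex-3-en-1-yl (2E)-4-[(TBS)oxy]-2-methylbut-2-enoate | C/C(=C\CO[Si](C)(C)C(C)(C)C)C(=O)O[C@H]1C(=O)C(CO[Si](C)(C)C(C)(C)C)=C[C@H](OC(=O)C(C)C)[C@@H]1C(C)C | intermediate
19 | (1R,5S,6S)-3-(hydroxymethyl)-5-(2-methylpropanoyloxy)-2-oxo-6-(propan-2-yl)cyclohex-3-en-1-yl (2E)-4-hydroxy-2-methylbut-2-enoate | C/C(=C\CO)C(=O)O[C@H]1C(=O)C(CO)=C[C@H](OC(=O)C(C)C)[C@@H]1C(C)C | target

## Step count and least certain steps

Total step count: 13. Longest linear sequence: 11 steps (steps 1, 2 and 5 to 13); steps 3 and 4 are the two-step branch to 9.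

Step 2 (key step, new method).
- What may go wrong: a second intermolecular allylation or oligomerisation may win over ring closure, because the tethered allyl complex has to wait for dehydrogenation of its own alcohol. Acetyl transfer from 3 to the hydroxyls of 2 under carbonate at 100 °C may consume the donor, and the 2-substituted allylic acetates may ionise slowly. The bicyclic ring-closing transition state may override the catalyst and give the meso cis diol.
- Fallback (known reactions only; sets out from 2, returns at 5): 2 is converted into its mono(4-methoxybenzyl) ether F1 (NaH, 4-methoxybenzyl chloride). The remaining primary alcohol undergoes the known intermolecular iridium-catalysed C-methallylation from the alcohol oxidation level (methallyl chloride, same catalyst system). This gives the (3S)-carbinol as two C2 epimers, of which the (2S,3S)-homoallylic alcohol F2 is separated and carried on. Silylation (TBSOTf, 2,6-lutidine) gives the silyl ether F3, DDQ the primary alcohol F4, and Dess–Martin oxidation the aldehyde F5. A Me2AlCl-promoted type 2 carbonyl-ene cyclisation forms C4–C3 and places the double bond exocyclic (cyclohexanol F6, mixture at the new carbinol). The new carbinol is corrected by Dess–Martin oxidation to the ketone F7 and reduction with LiBH(s-Bu)3 to the alcohol F8 (hydroxyl cis to isopropyl), and Bu4NF gives 5.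
- Cost: length, and loss of the other C2 epimer of F2, because in a stepwise route the isopropyl-bearing carbon is a stereocentre from the first bond formation on.

Step 5 (selective esterification).
- What may go wrong: insufficient discrimination between the equatorial and the axial hydroxyl, and over-acylation to the diester. The two hydroxyls differ only in their relationship to isopropyl.
- Fallback (sets out from 5, returns at 11): both hydroxyls are converted into tert-butyl carbonates to give the bis(tert-butyl carbonate) F9 (Boc2O, DMAP). Iodine (MeCN, −20 °C) then triggers iodocarbonate cyclisation, which is possible only for the carbonate that can become 1,3-diaxial with C2, the one on C4, and gives the bridged cyclic iodocarbonate F10. Trifluoroacetic acid removes the remaining tert-butyl carbonate (hydroxy iodocarbonate F11), the free C6 hydroxyl is esterified with 9 (DCC, DMAP) to the ester F12, and K2CO3 in methanol cleaves the cyclic carbonate and closes the epoxide, which gives 11 as a single spiro epimer.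
- What changes: the distinction rests on an intramolecular, conformation-gated reaction and not on a rate difference between two intermolecular acylations.

Step 7 (oxidation and epoxide opening).
- What may go wrong: base-induced loss of the C6 carboxylate from the β-acyloxy ketone, followed by aromatisation, may compete with the epoxide opening.
- Fallback (sets out from 10, returns at 14): dihydroxylation of the exocyclic alkene (OsO4 cat., N-methylmorpholine N-oxide) gives the triol F13, silylation of its primary hydroxyl the primary silyl ether F14, and Dess–Martin oxidation the β-hydroxy ketone F15. Dehydration with the Burgess reagent under neutral conditions (syn elimination towards the acidic C3–H) gives 14 directly.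

Step 9 (ketone reduction).
- What may go wrong: poor facial selectivity (delivery from the axial direction), or conjugate reduction.
- Fallback (sets out from 14, returns at 16): reduction under Luche conditions (NaBH4, CeCl3·7H2O, MeOH, −78 °C), which should favour axial delivery, gives the C4-epimeric alcohol F16. Mitsunobu esterification with isobutyric acid (PPh3, diisopropyl azodicarboxylate) inverts C4 and gives 16.

Step 11 (allylic hydroxylation).
- What may go wrong: the alkene carries two allylic oxygen substituents and may react too slowly with the electrophilic selenium reagent, or hydrogen may be taken from the silyloxymethyl group and not from C1.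
- Fallback (sets out from 14, returns at 17): the C1 oxygen is introduced at the enone stage by polar chemistry. 14 is converted into its linear silyl dienol ether F17 (TBSOTf, Et3N, γ-deprotonation at C1), which is oxidised at the γ-carbon with mCPBA (vinylogous Rubottom oxidation) to the γ-hydroxy enone F18. The C1 hydroxyl is protected as the triethylsilyl ether F19, the C4 ketone is reduced with LiBH(s-Bu)3 to the allylic alcohol F20 and acylated to the isobutyrate F21, and the triethylsilyl group is removed selectively (pyridinium p-toluenesulfonate, MeOH) to give 17.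
- Cost: the sequence is longer and passes through an acyloxy-substituted cyclohexadiene that must be kept cold, but the site of oxidation is fixed by the enol ether and not by a choice between C–H bonds.

## Further compounds

F1 | step 2 | 3-[(4-methoxyphenyl)methoxy]-2-(propan-2-yl)propan-1-ol (racemic) | COc1ccc(COCC(CO)C(C)C)cc1
F2 | step 2 | (2S,3S)-1-[(4-methoxyphenyl)methoxy]-5-methyl-2-(propan-2-yl)hex-5-en-3-ol | COc1ccc(COC[C@@H]([C@@H](O)CC(C)=C)C(C)C)cc1
F3 | step 2 | TBS ether of F2 at the secondary hydroxyl | COc1ccc(COC[C@@H]([C@@H](O[Si](C)(C)C(C)(C)C)CC(C)=C)C(C)C)cc1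
F4 | step 2 | (2S,3S)-3-[(TBS)oxy]-5-methyl-2-(propan-2-yl)hex-5-en-1-ol | OC[C@@H]([C@@H](O[Si](C)(C)C(C)(C)C)CC(C)=C)C(C)C
F5 | step 2 | (2R,3S)-3-[(TBS)oxy]-5-methyl-2-(propan-2-yl)hex-5-enal | O=C[C@@H]([C@@H](O[Si](C)(C)C(C)(C)C)CC(C)=C)C(C)C
F6 | step 2 | 3-[(TBS)oxy]-5-methylidene-2-(propan-2-yl)cyclohexan-1-ol, silyloxy trans to isopropyl, both epimers at the free carbinol | CC(C)(C)[Si](C)(C)O[C@H]1CC(=C)CC(O)[C@@H]1C(C)C
F7 | step 2 | 3-[(TBS)oxy]-5-methylidene-2-(propan-2-yl)cyclohexan-1-one, silyloxy trans to isopropyl | CC(C)(C)[Si](C)(C)O[C@H]1CC(=C)CC(=O)[C@@H]1C(C)C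
F8 | step 2 | mono-TBS ether of 5 at the hydroxyl trans to isopropyl | CC(C)(C)[Si](C)(C)O[C@H]1CC(=C)C[C@H](O)[C@@H]1C(C)C
F9 | step 5 | di-tert-butyl (1S,3S)-5-methylidene-2-(propan-2-yl)cyclohexane-1,3-diyl dicarbonate | CC(C)(C)OC(=O)O[C@H]1CC(=C)C[C@H](OC(=O)OC(C)(C)C)C1C(C)C
F10 | step 5 | tert-butyl 1-(iodomethyl)-3-oxo-6-(propan-2-yl)-2,4-dioxabicyclo[3.3.1]nonan-7-yl carbonate (cyclic carbonate bridging C4 and C2) | CC(C)(C)OC(=O)O[C@H]1C[C@@]2(CI)C[C@H](OC(=O)O2)[C@@H]1C(C)C
F11 | step 5 | 7-hydroxy-1-(iodomethyl)-6-(propan-2-yl)-2,4-dioxabicyclo[3.3.1]nonan-3-one | O[C@H]1C[C@@]2(CI)C[C@H](OC(=O)O2)[C@@H]1C(C)C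
F12 | step 5 | ester of F11 with 9 at the C6 hydroxyl | C/C(=C\CO[Si](C)(C)C(C)(C)C)C(=O)O[C@H]1C[C@@]2(CI)C[C@H](OC(=O)O2)[C@@H]1C(C)C
F13 | step 7 | (1S,2S,3S)-3,5-dihydroxy-5-(hydroxymethyl)-2-(propan-2-yl)cyclohexyl (2E)-4-[(TBS)oxy]-2-methylbut-2-enoate, both C5 epimers | C/C(=C\CO[Si](C)(C)C(C)(C)C)C(=O)O[C@H]1CC(O)(CO)C[C@H](O)[C@@H]1C(C)C
F14 | step 7 | primary TBS ether of F13 | C/C(=C\CO[Si](C)(C)C(C)(C)C)C(=O)O[C@H]1CC(O)(CO[Si](C)(C)C(C)(C)C)C[C@H](O)[C@@H]1C(C)C
F15 | step 7 | (1S,2R)-5-hydroxy-5-{[(TBS)oxy]methyl}-3-oxo-2-(propan-2-yl)cyclohexyl (2E)-4-[(TBS)oxy]-2-methylbut-2-enoate, both C5 epimers | C/C(=C\CO[Si](C)(C)C(C)(C)C)C(=O)O[C@H]1CC(O)(CO[Si](C)(C)C(C)(C)C)CC(=O)[C@@H]1C(C)C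
F16 | step 9 | C4 epimer of 15 (hydroxyl trans to isopropyl) | C/C(=C\CO[Si](C)(C)C(C)(C)C)C(=O)O[C@H]1CC(CO[Si](C)(C)C(C)(C)C)=C[C@@H](O)[C@@H]1C(C)C
F17 | step 11 | TBS dienol ether of 14 (C4–O–Si, double bonds C3=C4 and C1=C2) | C/C(=C\CO[Si](C)(C)C(C)(C)C)C(=O)O[C@H]1C=C(CO[Si](C)(C)C(C)(C)C)C=C(O[Si](C)(C)C(C)(C)C)[C@@H]1C(C)C
F18 | step 11 | C1-hydroxy derivative of 14 (γ-hydroxy enone, either configuration at C1) | C/C(=C\CO[Si](C)(C)C(C)(C)C)C(=O)O[C@H]1C(O)C(CO[Si](C)(C)C(C)(C)C)=CC(=O)[C@@H]1C(C)C
F19 | step 11 | C1 triethylsilyl ether of F18 | C/C(=C\CO[Si](C)(C)C(C)(C)C)C(=O)O[C@H]1C(O[Si](CC)(CC)CC)C(CO[Si](C)(C)C(C)(C)C)=CC(=O)[C@@H]1C(C)C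
F20 | step 11 | C4 alcohol from F19 (hydroxyl cis to isopropyl) | C/C(=C\CO[Si](C)(C)C(C)(C)C)C(=O)O[C@H]1C(O[Si](CC)(CC)CC)C(CO[Si](C)(C)C(C)(C)C)=C[C@H](O)[C@@H]1C(C)C
F21 | step 11 | C4 isobutyrate of F20 (C1 triethylsilyl ether of 17) | C/C(=C\CO[Si](C)(C)C(C)(C)C)C(=O)O[C@H]1C(O[Si](CC)(CC)CC)C(CO[Si](C)(C)C(C)(C)C)=C[C@H](OC(=O)C(C)C)[C@@H]1C(C)C
A1 | alternative 1 | methyl 2-oxo-2H-pyran-3-carboxylate | COC(=O)C1=CC=COC1=O
A2 | alternative 1 | 1-methoxy-4-({[(1E)-3-methylbut-1-en-1-yl]oxy}methyl)benzene | COc1ccc(CO/C=C/C(C)C)cc1
A3 | alternative 1 | methyl 7-isopropyl-8-[(4-methoxybenzyl)oxy]-3-oxo-2-oxabicyclo[2.2.2]oct-5-ene-4-carboxylate, alkoxy endo, isopropyl exo | COc1ccc(CO[C@H]2[C@@]3(C(=O)OC)C=C[C@H](OC3=O)[C@@H]2C(C)C)cc1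
A4 | alternative 2 | 4,4-dimethoxycyclohexa-2,5-dien-1-one | COC1(OC)C=CC(=O)C=C1
A5 | alternative 2 | diisopropylzinc | CC(C)[Zn]C(C)C
A6 | alternative 2 | trans-6-hydroxy-5-isopropyl-4,4-dimethoxycyclohex-2-en-1-one, single enantiomer | O[C@H]1C(=O)C=CC(OC)(OC)[C@@H]1C(C)C
A7 | alternative 3 | (3Z)-3-{[(tert-butyldimethylsilyl)oxy]methyl}-7-methyl-1,2-dioxoocta-3,6-dien-5-yl 2-methylpropanoate, single enantiomer | O=CC(=O)/C(CO[Si](C)(C)C(C)(C)C)=C\[C@H](OC(=O)C(C)C)C=C(C)C
A8 | alternative 3 | 6-hydroxy-4-(isobutyryloxy)-5-isopropenyl-2-[(tert-butyldimethylsilyloxy)methyl]cyclohex-2-en-1-one, 4,5-cis and 5,6-trans | O[C@H]1C(=O)C(CO[Si](C)(C)C(C)(C)C)=C[C@H](OC(=O)C(C)C)[C@@H]1C(C)=C
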